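**Plan**

1. Ring numbering used here: C1(=O), C2(OH), C3(docosyl), C4(=O), C5(OMe), C6(H). The retrosynthesis cuts C5–C6 and C3–C4 of the quinone ring together, then the bond from C3 to the docosyl chain.
2. Enabling feature: the ring is the 2-enol and 5-methyl enol ether of cyclohexane-1,2,4,5-tetraone. C1/C2 are an α-diketone with two nucleophilic α-carbons (C6, C3), and C4/C5 are an oxalyl unit, so the quinone can arise by condensation alone, with no oxidation step.
3. Forward: the chain is joined first (hydrazone alkylation with 1-bromodocosane, hydrolysis to hexacosane-2,3-dione). The diketone is armed as its bis-silyl dienol ether, and the ring is made last by a one-pot [4+2] cyclocondensation with methyl trimethoxyacetate (C5 enters as orthoester and keeps one OMe, C4 enters as ester).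
4. Stereochemistry: the target has no stereocentre. The hydrazone and enol ether geometries drawn for 2, 4, 6 and 8 are the expected ones and are of no consequence. Compounds 1, 3 and 7 are taken as purchasable.

Key step: step 4

**Route**

Step 1
Reactants: 1 3,3-dimethoxybutan-2-one
Product: 2 (E)-3,3-dimethoxybutan-2-one N,N-dimethylhydrazone
Conditions: Me2NNH2 (3 equiv), EtOH, 4 Å MS, 70 °C
Reagents that add atoms: N,N-dimethylhydrazine, CN(C)N
Why: Hydrazone condensation under non-acidic, dehydrating conditions should leave the dimethyl ketal intact and give a hydrazone whose only α-C–H bonds are those of the C-methyl group.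

Step 2
Reactants: 2 (E)-3,3-dimethoxybutan-2-one N,N-dimethylhydrazone; 3 1-bromodocosane
Product: 5 hexacosane-2,3-dione, via alkylated hydrazone ketal 4 (not isolated)
Conditions: LiN(iPr)2, THF, 0 °C; 3 in THF, 0 °C → rt; then 3 M HCl, THF, 50 °C
Reagents that add atoms: water, O
Why: Azaenolate alkylation of an N,N-dimethylhydrazone can place the chain only on the methyl carbon, and acid hydrolysis of hydrazone and ketal in the same flask should then unmask the 1,2-diketone.

Step 3
Reactants: 5 hexacosane-2,3-dione
Product: 6 (3Z)-2,3-bis(trimethylsilyloxy)hexacosa-1,3-diene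
Conditions: TMSOTf (2.3 equiv), Et3N (3 equiv), CH2Cl2, 0 °C → rt; pentane extraction
Reagents that add atoms: trimethylsilyl trifluoromethanesulfonate, C[Si](C)(C)OS(=O)(=O)C(F)(F)F
Why: Double soft enolisation and O-silylation of a 1,2-diketone, as in the preparation of 2,3-bis(trimethylsilyloxy)buta-1,3-diene from biacetyl, can give only this diene because each carbonyl has a single enolisable side.

Step 4
Reactants: 6 (3Z)-2,3-bis(trimethylsilyloxy)hexacosa-1,3-diene; 7 methyl 2,2,2-trimethoxyacetate
Product: 10 3-docosyl-2-hydroxy-5-methoxycyclohexa-2,5-diene-1,4-dione, via keto ketal ester 8 (not isolated), via cyclic dimethyl ketal 9 (not isolated)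
Conditions: TMSOTf (0.2 equiv), CH2Cl2, -40 → 0 °C; then KOtBu (2.2 equiv), THF, -20 °C → rt; 1 M HCl
Reagents that add atoms: none
Why: Proposed new method: TMSOTf should ionise orthoester 7 to the dimethoxycarbenium ion (MeO)2C(+)CO2Me, which the unsubstituted CH2 terminus of diene 6 captures (Mukaiyama-type addition of a silyl enol ether to an orthoester) to give 8; KOtBu then cleaves the remaining silyl enol ether to the potassium enolate, whose docosyl-bearing carbon attacks the ester carbonyl (Dieckmann-type Claisen condensation) to give 9, and E1cB loss of methanol from the ketal leaves the vinylogous methyl ester of 10. The overall change is a redox-neutral formal [4+2] cyclocondensation whose nearest known relatives are the formal [3+3] cyclocondensations of 1,3-bis(silyloxy)dienes with 1,3-dielectrophiles and the double Claisen condensation of ketones with oxalate esters. The six-membered ring closes by a 6-(enolendo)-exo-trig C-acylation, and deprotonation of the resulting vinylogous acid makes the closure irreversible. No stereocentre is formed. The step needs regioselection between the two diene termini and between the two oxalyl carbons: the hindered carbenium ion should react at the CH2 terminus and not at the CH-docosyl terminus, the enone-type silyl enol ether left in 8 is too deactivated for a second addition, and only the ester carbon can act as acyl donor in the basic phase, so the methoxy group must end next to the ring CH. If methanol is lost from 8 before ring closure, reversible methoxide addition to the resulting enol ether should still allow the geometry needed for closure to be reached.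

**Compound list**

1 | 3,3-dimethoxybutan-2-one | CC(=O)C(C)(OC)OC | starting material
2 | (E)-3,3-dimethoxybutan-2-one N,N-dimethylhydrazone | C/C(=N\N(C)C)C(C)(OC)OC | intermediate
3 | 1-bromodocosane | CCCCCCCCCCCCCCCCCCCCCCBr | starting material
4 | (E)-2,2-dimethoxyhexacosan-3-one N,N-dimethylhydrazone (not isolated) | CCCCCCCCCCCCCCCCCCCCCCC/C(=N\N(C)C)C(C)(OC)OC | intermediate
5 | hexacosane-2,3-dione | CC(=O)C(=O)CCCCCCCCCCCCCCCCCCCCCCC | intermediate
6 | (3Z)-2,3-bis(trimethylsilyloxy)hexacosa-1,3-diene | C=C(O[Si](C)(C)C)/C(O[Si](C)(C)C)=C/CCCCCCCCCCCCCCCCCCCCCC | intermediate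
7 | methyl 2,2,2-trimethoxyacetate | COC(=O)C(OC)(OC)OC | starting material
8 | methyl (5Z)-2,2-dimethoxy-4-oxo-5-(trimethylsilyloxy)octacos-5-enoate (not isolated) | COC(=O)C(OC)(OC)CC(=O)/C(O[Si](C)(C)C)=C/CCCCCCCCCCCCCCCCCCCCCC | intermediate
9 | 3-docosyl-2-hydroxy-5,5-dimethoxycyclohex-2-ene-1,4-dione (not isolated) | CCCCCCCCCCCCCCCCCCCCCCC1=C(O)C(=O)CC(OC)(OC)C1=O | intermediate
10 | 3-docosyl-2-hydroxy-5-methoxycyclohexa-2,5-diene-1,4-dione | CCCCCCCCCCCCCCCCCCCCCCC1=C(O)C(=O)C=C(OC)C1=O | target

**Count and risks**

Total step count: 4. Longest linear sequence: 4 steps (1 → 2 → 5 → 6 → 10).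

Steps most likely to fail:

1. Step 4. Ionisation of the ester-bearing orthoester may be slow, so that protodesilylation of the diene outruns C–C bond formation. Attack may occur through the substituted diene terminus, which would put the methoxy group next to the chain. In the basic phase, O-acylation or a benzilic-type rearrangement of the diketone unit may compete with ring closure. The fallback uses known chemistry, sets out from 3 and comes back at 10. 2,3,5,6-Tetramethoxyphenyllithium (from 1,2,4,5-tetramethoxybenzene and n-BuLi in THF) is alkylated with 3 to give 1-docosyl-2,3,5,6-tetramethoxybenzene F1. Oxidative demethylation with (NH4)2Ce(NO3)6 in MeCN/H2O should give 3-docosyl-2,5-dimethoxycyclohexa-2,5-diene-1,4-dione F2. Selective hydrolysis with HClO4 in dioxane of the methoxy group flanked by the alkyl chain should then give 10.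

2. Step 2. The SN2 alkylation may be sluggish because the C22 bromide and the lithium azaenolate are poorly soluble together at low temperature. Elimination from the bromide and acid-induced aldol self-condensation of the diketone during hydrolysis are further risks. The fallback sets out from 3 and comes back at 5. But-2-yne is lithiated at the propargylic position (n-BuLi, THF/TMEDA) and alkylated with 3 to give hexacos-2-yne F3. Oxidation of the alkyne with RuO2 (cat.)/NaIO4 in CCl4/MeCN/H2O should give 5.

3. Step 3. The second enolisation may be incomplete, and silyl groups may be lost to adventitious water on isolation. The fallback sets out from 5, avoids the silyl dienol ether altogether and comes back at 10. A double Claisen condensation of 5 with dimethyl oxalate (NaOMe, MeOH/THF) should give 3-docosyl-2,5-dihydroxycyclohexa-2,5-diene-1,4-dione F4. Acid-catalysed vinylogous esterification under equilibrating conditions (MeOH, cat. H2SO4) should then methylate the hydroxyl next to the ring CH and not the one flanked by the chain, giving 10.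

**Further compounds**

F1 | step 4 | 1-docosyl-2,3,5,6-tetramethoxybenzene | CCCCCCCCCCCCCCCCCCCCCCc1c(OC)c(OC)cc(OC)c1OC
F2 | step 4 | 3-docosyl-2,5-dimethoxycyclohexa-2,5-diene-1,4-dione | CCCCCCCCCCCCCCCCCCCCCCC1=C(OC)C(=O)C=C(OC)C1=O
F3 | step 2 | hexacos-2-yne | CC#CCCCCCCCCCCCCCCCCCCCCCCCC
F4 | step 3 | 3-docosyl-2,5-dihydroxycyclohexa-2,5-diene-1,4-dione | CCCCCCCCCCCCCCCCCCCCCCC1=C(O)C(=O)C=C(O)C1=O
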